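Remark on the chemistry: the ring is numbered C1 (side-chain carbon), C2 (CH2), C3–C4 (epoxide, methyl on C4), C5 (ketone), C6 (ester carbinol), and the chain C7(=C14H2)–C8(ester)–C9–C10=C11. In this numbering the target is (1S,3S,4S,6S,8R). 2,2-Dimethoxyacetaldehyde is taken as its commercial aqueous solution.

## The problem

The target is a monocyclic sesquiterpenoid diester. Five of the six ring carbons are functionalised: the side chain on C1, an epoxide across C3–C4 with the methyl group on C4, a ketone at C5 and a senecioate on C6. The ring is joined through C1–C7 to a chain with a 1,1-disubstituted alkene (C7=C14), a second senecioate on C8 and a prenyl end.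

There are five stereocentres. In the ring, C1 and C6 are trans, and the epoxide oxygen lies on the face of the C1 substituent, anti to the C6 ester. These ring centres can pass information to one another: C1 and C6 by thermodynamic preference, the epoxide through a temporary C5 hydroxyl. C8 is cut off from the ring by the sp2 carbon C7, so it must be set by a reagent and brought in as a single enantiomer.

The molecule tolerates little. The senecioates are cleaved or deconjugated by alkoxide or strong base. C6 is an epimerisable α-acyloxy ketone. Loss of senecioic acid across C1–C6 from any C3=C4 enone intermediate ends in a phenol. The epoxy ketone and the skipped dienes are acid-sensitive. The last steps must therefore be near neutral.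

The enabling feature is that C1 is β to the C5 carbonyl through C6, while C3=C4 (the alkene behind the epoxide) is the α,β-bond of the same carbonyl. The ring is thus the sum of a Michael addition (C6 to C1) and an aldol condensation (C4 to C3) between a C4–C5–C6 α-acyloxy ketone and a C3–C2–C1 enal. The C1 substituent can be held as a carboxyl group until the chain is attached.

## Retrosynthesis

**Epoxide and C5 oxidation level (21 back to 18).** The two C–O bonds of the epoxide are removed first. Direct nucleophilic epoxidation of enone 18 is rejected: it needs basic peroxide in the presence of two senecioates, and in 5-substituted 2-methylcyclohex-2-enones the peroxide enters anti to the ring substituent, which is the wrong face here. Target 21 is therefore traced to epoxy alcohol 20 (oxidation), 20 to allylic alcohol 19 (hydroxyl-directed epoxidation) and 19 to enone 18 (1,2-reduction). The forward sequence needs axial hydride delivery at C5, so that the hydroxyl is cis to the C1 substituent and then delivers oxygen to that face. It costs three steps and adds no carbon, but every ring stereocentre is now derived from C1 and C6 of 18.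

**C1–C7 (18 back to 17 and 16).** This cut divides 18 into the ring as redox-active ester 17 and the chain as alkenyl bromide 16, two pieces of similar size, each with its own stereochemistry. C1 is not α to a carbonyl, so enolate alkylation is not available, and conjugate addition to a C1=C6 enone is incompatible with the C6 oxygen. Cuts at C7–C8 or C1–C2 would leave C8 or the ring stereocentres to be made on a large intermediate. A C1 radical from a carboxylate joined to an sp2 bromide under nickel catalysis fits the carboxyl handle that the annulation supplies. The forward reaction must form the bond anti to the C6 ester and must spare the enone, the α-acyloxy ketone and the allylic ester.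

**Active ester (17 back to 10).** The N–O ester bond is cut; acid 10 is the handle carrier and the product of the key step.

**Ring (10 back to 4 and 7).** C6–C1 and C3=C4 are cut together, with a tert-butoxycarbonyl group added back on C6 as a traceless activator. This leads to α-acyloxy β-ketoester 4 and enal 7, two achiral four- and five-carbon pieces. The cut is preferred to ring closures that need the chain already in place, because it makes the ring, the C6 ester, the C5 ketone and the C3=C4 alkene at the right oxidation level in one flask. The forward reaction needs an amine catalyst to choose the face of the enal at C1, after which C6 follows by equilibration to the trans isomer.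

**Fragments 4 and 7.** Ketoester 4 is cut at the C6–O bond to chloride 2 and acid 3; 2 comes from ketoester 1 by chlorination. Enal 7 is cut at its C1=C2 bond (olefination) to acetal 6 and, one step further, aldehyde 5.

**Side chain (16 back to 11).** The ester C–O bond of 16 is cut to alcohol 15 and acid 3. C8 is set by reduction of ketone 14, where the bromovinyl group gives the catalyst a clear large substituent. Ketone 14 comes from racemic alcohol 13, which is cut at C7–C8 into aldehyde 12 and a 1-bromovinyl nucleophile; 12 is the oxidation product of alcohol 11.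

## Roads not taken

**Alternative 1: pinacol closure of C5–C6.** The ring is cut between the two oxygen-bearing carbons. The precursor is dialdehyde A2, (2Z,5S,7R)-7-[(tert-butyldimethylsilyl)oxy]-5-formyl-2,10-dimethyl-6-methylideneundeca-2,9-dienal, with the chain already on C1. SmI2 would couple the two formyl carbons to cis-diol A1.
- Merits: the ring and both ring oxygens arise in one step, the chain rides through, and C1 is never re-set.
- Weak points:
  - One aldehyde of A2 is a 2-methyl enal, whose ketyl is an allyl-type radical anion; conjugate reduction and coupling through the γ-carbon compete.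
  - The other aldehyde sits on C1, which is α to the formyl group and allylic to C7=C14, so epimerisation and migration of the alkene into conjugation threaten before coupling.
  - The cis-diol places the C5 hydroxyl on the face of the C6 oxygen, opposite to where the epoxide must go. It cannot direct the epoxidation and would have to be oxidised and reduced again.
  - The two secondary hydroxyls must be told apart, the silyl ether exchanged for the ester, and A2 itself needs a long linear build.
- Comparison: this route is better in that no radical coupling at C1 is needed. The chosen plan sets against that a convergent union of two small fragments and a catalytic ring synthesis that delivers C5 and C6 at their final oxidation levels.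

**Alternative 2: silyl-diene Diels–Alder.** C1–C2 and C5–C6 are cut. Diene A4, (E)-dimethyl(2-methylbuta-1,3-dien-1-yl)(propan-2-yloxy)silane, and β-acyloxy enone A5 would combine under MgBr2·OEt2 to cycloadduct A3.
- Merits: three ring stereocentres (C1, C5, C6) are set at once. The trans C1/C6 relation follows from the E-dienophile. The C5 silyl group is a masked hydroxyl on the face that later directs epoxidation. This is more stereochemistry per step than the annulation offers.
- Weak points:
  - A5 is a donor-substituted, sluggish dienophile that can lose its acyloxy group under Lewis acid.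
  - Regiochemistry rests on the methyl group alone, since a terminal silyl group directs weakly.
  - Facial control needs the C8 ether in the wrong (S) configuration, so C8 must later be inverted by a Mitsunobu esterification at a hindered carbinol.
  - The C7 ketone must be methylenated between two enolisable stereocentres.
  - The C5 silane is allylic and prone to protodesilylation before its Fleming–Tamao oxidation.
- Comparison: the post-cycloaddition sequence is clearly longer than the endgame of the chosen plan, which has to set against the denser key step only the later re-setting of C1.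

**Alternative 3: ring-closing metathesis at C3=C4.** The acyclic triene A7 carries all esters. The second-generation Grubbs catalyst RuCl2(=CHPh)(PCy3)(H2IMes) would join its allyl terminus to the isopropenyl ketone to give A6, which is identical with compound 18.
- Merits: this is the most reliable ring closure of the four. Of the six alkenes only the monosubstituted allyl group and the 2-propenyl ketone are reactive partners that can form an unstrained ring. The endgame is shared with the chosen route, and no radical step is needed.
- Weak points: all stereochemical work moves into A7. The anti C1/C6 pair next to an epimerisable α-acyloxy ketone, and C8, must be fixed by acyclic control in a linear sequence, with a reactive isopropenyl ketone carried along.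
- Comparison: in ring-forming reliability this route is better. The chosen plan sets against it brevity and convergence: the ring with its two stereocentres comes from achiral materials in one catalytic operation.

Key step: step 5

## Route

Step 1
Reactants: 1 tert-butyl 3-oxopentanoate
Product: 2 tert-butyl 2-chloro-3-oxopentanoate (racemic)
Conditions: SO2Cl2 (1.0 equiv), CH2Cl2, 0 °C to rt
Reagents that add atoms: sulfuryl chloride, O=S(=O)(Cl)Cl
Why: Electrophilic α-chlorination of the β-ketoester enol occurs at the doubly activated carbon; one equivalent of reagent should stop at the monochloride.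

Step 2
Reactants: 2 tert-butyl 2-chloro-3-oxopentanoate; 3 3-methylbut-2-enoic acid
Product: 4 tert-butyl 2-[(3-methylbut-2-enoyl)oxy]-3-oxopentanoate (racemic)
Conditions: KHCO3, DMF, rt
Reagents that add atoms: none
Why: SN2 displacement of the doubly activated secondary chloride by the carboxylate, the standard route to 2-acyloxy β-ketoesters; the weak base should not deconjugate the senecioate.

Step 3
Reactants: 5 2,2-dimethoxyacetaldehyde
Product: 6 tert-butyl (2E)-4,4-dimethoxybut-2-enoate
Conditions: Ph3P=CHCO2tBu, CH2Cl2, rt
Reagents that add atoms: tert-butyl 2-(triphenyl-λ5-phosphanylidene)acetate, CC(C)(C)OC(=O)C=P(c1ccccc1)(c1ccccc1)c1ccccc1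
Why: Wittig reaction of an ester-stabilised ylide, which should give the E-enoate and tolerates the water of the commercial aldehyde solution.

Step 4
Reactants: 6 tert-butyl (2E)-4,4-dimethoxybut-2-enoate
Product: 7 tert-butyl (2E)-4-oxobut-2-enoate
Conditions: Amberlyst-15, acetone/H2O, rt
Reagents that add atoms: water, O
Why: Acid-catalysed acetal hydrolysis on a sulfonic acid resin is mild enough at room temperature to leave the tert-butyl ester and the E-alkene untouched.

Step 5
Reactants: 4 tert-butyl 2-[(3-methylbut-2-enoyl)oxy]-3-oxopentanoate; 7 tert-butyl (2E)-4-oxobut-2-enoate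
Product: 10 (1R,6S)-4-methyl-6-[(3-methylbut-2-enoyl)oxy]-5-oxocyclohex-3-ene-1-carboxylic acid, via Michael adduct 8 (not isolated), via cyclohexenone diester 9 (not isolated)
Conditions: (S)-2-{bis[3,5-bis(trifluoromethyl)phenyl][(trimethylsilyl)oxy]methyl}pyrrolidine (10 mol%), PhCO2H (10 mol%), toluene, 0 °C to rt; then TsOH·H2O (1.0 equiv), toluene, 80 °C
Reagents that add atoms: none
Why: The secondary amine condenses with enal 7 to an E-iminium ion, one face of which is covered by the diaryl(silyloxy)methyl group; the enol of 4 adds to the iminium β-carbon C1 (the carbon bearing the ester) from the open face, forming C6–C1 and setting C1 as R in adduct 8, while the fully substituted C6 forms as both epimers, which does not matter. On heating with TsOH the enol of the ethyl ketone (C4) attacks the aldehyde carbon C3 in a 6-(enolexo)-exo-trig aldol closure and water is lost to give enone 9; this is the only closure open, because C6 has no hydrogen and the aldehyde enol could only form a four-membered ring. The acid then removes both tert-butyl groups as 2-methylpropene, and the β-keto acid at C6 loses CO2 through its cyclic transition state, whereas the C1 acid is γ to the ketone and stays. Protonation of the resulting enol and acid-mediated equilibration at C6 should place the senecioate trans to the C1 carboxyl (both pseudo-equatorial), so the catalyst-set C1 fixes the absolute configuration of C6 as S. The closest known reaction is the diarylprolinol silyl ether-catalysed Michael addition of tert-butyl β-ketoesters to enals followed by TsOH-mediated aldol condensation and decarboxylation to cyclohex-2-enones. The step needs attack at the iminium β-carbon instead of conjugate addition to the ester (secured by iminium activation), one enal face (secured by the catalyst), and retention of the C6 ester (secured by working under acid, where elimination across C1–C6 has no enolate to start from). Enal 7 has no γ-hydrogen, so no dienamine pathway competes.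

Step 6
Reactants: 11 4-methylpent-3-en-1-ol
Product: 12 4-methylpent-3-enal
Conditions: Dess–Martin periodinane, NaHCO3, CH2Cl2, 0 °C to rt; used as a solution
Reagents that add atoms: none
Why: Dess–Martin oxidation of a primary alcohol under buffered, non-basic conditions should give the β,γ-unsaturated aldehyde without moving the alkene into conjugation.

Step 7
Reactants: 12 4-methylpent-3-enal
Product: 13 rac-2-bromo-6-methylhepta-1,5-dien-3-ol
Conditions: bromoethene, LiN(iPr)2, THF/Et2O/pentane, −110 °C; then 12, −110 to −78 °C; aq. NH4Cl
Reagents that add atoms: bromoethene, C=CBr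
Why: 1,2-Addition of 1-bromo-1-lithioethene, formed by α-deprotonation of bromoethene and stable only at very low temperature, to the aldehyde forms C7–C8; the new centre is racemic and is corrected in steps 8 and 9.

Step 8
Reactants: 13 rac-2-bromo-6-methylhepta-1,5-dien-3-ol
Product: 14 2-bromo-6-methylhepta-1,5-dien-3-one
Conditions: Dess–Martin periodinane, NaHCO3, CH2Cl2, 0 °C
Reagents that add atoms: none
Why: Dess–Martin oxidation of the secondary allylic alcohol; the neutral medium should keep the skipped enone from isomerising to the conjugated dienone.

Step 9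
Reactants: 14 2-bromo-6-methylhepta-1,5-dien-3-one
Product: 15 (3R)-2-bromo-6-methylhepta-1,5-dien-3-ol
Conditions: (S)-2-methyl-CBS-oxazaborolidine (20 mol%), catecholborane, toluene, −78 °C
Reagents that add atoms: none
Why: Corey–Bakshi–Shibata reduction, for which α-bromo enones are favourable substrates: the 1-bromovinyl group acts as the large substituent, and the (S)-catalyst should then deliver hydride to the face that gives the (R)-carbinol. Catecholborane is chosen because it does not hydroborate the trisubstituted alkene at this temperature.

Step 10
Reactants: 15 (3R)-2-bromo-6-methylhepta-1,5-dien-3-ol; 3 3-methylbut-2-enoic acid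
Product: 16 (3R)-2-bromo-6-methylhepta-1,5-dien-3-yl 3-methylbut-2-enoate
Conditions: DCC, DMAP (10 mol%), CH2Cl2, 0 °C to rt
Reagents that add atoms: none
Why: Steglich esterification acylates the oxygen, so C8 keeps its configuration; no base strong enough to deconjugate the senecioate is present.

Step 11
Reactants: 10 (1R,6S)-4-methyl-6-[(3-methylbut-2-enoyl)oxy]-5-oxocyclohex-3-ene-1-carboxylic acid
Product: 17 1,3-dioxoisoindolin-2-yl (1R,6S)-4-methyl-6-[(3-methylbut-2-enoyl)oxy]-5-oxocyclohex-3-ene-1-carboxylate
Conditions: N-hydroxyphthalimide, DIC, DMAP (5 mol%), CH2Cl2, 0 °C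
Reagents that add atoms: N-hydroxyphthalimide, O=C1c2ccccc2C(=O)N1O
Why: Carbodiimide esterification to the redox-active ester; low temperature and a minimum of base are used because the C1 hydrogen of the activated ester lies next to the C6 leaving group.

Step 12
Reactants: 17 1,3-dioxoisoindolin-2-yl (1R,6S)-4-methyl-6-[(3-methylbut-2-enoyl)oxy]-5-oxocyclohex-3-ene-1-carboxylate; 16 (3R)-2-bromo-6-methylhepta-1,5-dien-3-yl 3-methylbut-2-enoate
Product: 18 (1S,6S)-3-methyl-6-{(3R)-6-methyl-3-[(3-methylbut-2-enoyl)oxy]hepta-1,5-dien-2-yl}-2-oxocyclohex-3-en-1-yl 3-methylbut-2-enoate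
Conditions: NiBr2(dme) (10 mol%), 4,4′-di-tert-butyl-2,2′-bipyridine (10 mol%), Zn dust (2 equiv), DMA, rt
Reagents that add atoms: none
Why: Nickel-catalysed reductive decarboxylative alkenylation (cross-electrophile coupling): single-electron reduction of 17 releases CO2 and phthalimide anion and leaves a C1 radical, which is captured by the alkenylnickel bromide formed from 16 and zerovalent nickel; reductive elimination from trivalent nickel forms C1–C7. C1 passes through a planar radical and should be re-set by the neighbouring C6 ester, the new bond forming on the opposite ring face to give the trans isomer; C6 and C8 are not touched.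

Step 13
Reactants: 18 (1S,6S)-3-methyl-6-{(3R)-6-methyl-3-[(3-methylbut-2-enoyl)oxy]hepta-1,5-dien-2-yl}-2-oxocyclohex-3-en-1-yl 3-methylbut-2-enoate
Product: 19 (1S,2S,6S)-2-hydroxy-3-methyl-6-{(3R)-6-methyl-3-[(3-methylbut-2-enoyl)oxy]hepta-1,5-dien-2-yl}cyclohex-3-en-1-yl 3-methylbut-2-enoate
Conditions: NaBH4, CeCl3·7H2O, MeOH, −78 °C
Reagents that add atoms: none
Why: Luche 1,2-reduction of the enone; in the half-chair with the C1 and C6 substituents equatorial, axial hydride attack at C5 should give the equatorial alcohol, cis to the C1 side chain and trans to the C6 ester, as is usual for 5-substituted 2-methylcyclohex-2-enones. The conjugated esters are not reduced at this temperature.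

Step 14
Reactants: 19 (1S,2S,6S)-2-hydroxy-3-methyl-6-{(3R)-6-methyl-3-[(3-methylbut-2-enoyl)oxy]hepta-1,5-dien-2-yl}cyclohex-3-en-1-yl 3-methylbut-2-enoate
Product: 20 (1R,2R,3S,4S,6S)-2-hydroxy-1-methyl-4-{(3R)-6-methyl-3-[(3-methylbut-2-enoyl)oxy]hepta-1,5-dien-2-yl}-7-oxabicyclo[4.1.0]heptan-3-yl 3-methylbut-2-enoate
Conditions: VO(acac)2 (5 mol%), t-BuOOH (1.2 equiv), CH2Cl2, 0 °C to rt
Reagents that add atoms: tert-butyl hydroperoxide, CC(C)(C)OO
Why: Vanadium-catalysed hydroxyl-directed epoxidation: the vanadate ester of the C5 alcohol delivers the peroxide oxygen to the adjacent C3=C4 bond on the face of the hydroxyl, setting C3 and C4 cis to the C1 side chain. The prenyl, methylidene and senecioate alkenes have no allylic hydroxyl and should not react.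

Step 15
Reactants: 20 (1R,2R,3S,4S,6S)-2-hydroxy-1-methyl-4-{(3R)-6-methyl-3-[(3-methylbut-2-enoyl)oxy]hepta-1,5-dien-2-yl}-7-oxabicyclo[4.1.0]heptan-3-yl 3-methylbut-2-enoate
Product: 21 (1S,3S,4S,6S)-1-methyl-4-{(3R)-6-methyl-3-[(3-methylbut-2-enoyl)oxy]hepta-1,5-dien-2-yl}-2-oxo-7-oxabicyclo[4.1.0]heptan-3-yl 3-methylbut-2-enoate
Conditions: Dess–Martin periodinane, NaHCO3, CH2Cl2, 0 °C to rt
Reagents that add atoms: none
Why: Dess–Martin oxidation of the secondary alcohol restores the C5 ketone under buffered neutral conditions, which should leave the epoxide and both esters intact and C6 unepimerised.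

## Compound list

1 | tert-butyl 3-oxopentanoate | CCC(=O)CC(=O)OC(C)(C)C | starting material
2 | tert-butyl 2-chloro-3-oxopentanoate (racemic) | CCC(=O)C(Cl)C(=O)OC(C)(C)C | intermediate
3 | 3-methylbut-2-enoic acid | CC(C)=CC(=O)O | starting material
4 | tert-butyl 2-[(3-methylbut-2-enoyl)oxy]-3-oxopentanoate (racemic) | CCC(=O)C(OC(=O)C=C(C)C)C(=O)OC(C)(C)C | intermediate
5 | 2,2-dimethoxyacetaldehyde | COC(OC)C=O | starting material
6 | tert-butyl (2E)-4,4-dimethoxybut-2-enoate | COC(OC)/C=C/C(=O)OC(C)(C)C | intermediate
7 | tert-butyl (2E)-4-oxobut-2-enoate | O=C/C=C/C(=O)OC(C)(C)C | intermediate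
8 | di-tert-butyl (3R)-2-[(3-methylbut-2-enoyl)oxy]-3-(2-oxoethyl)-2-propanoylbutanedioate (both C2 epimers; not isolated) | CC(C)(C)OC(=O)[C@H](CC=O)C(OC(=O)C=C(C)C)(C(=O)CC)C(=O)OC(C)(C)C | intermediate
9 | di-tert-butyl (1R)-4-methyl-6-[(3-methylbut-2-enoyl)oxy]-5-oxocyclohex-3-ene-1,6-dicarboxylate (both C6 epimers; not isolated) | CC(C)(C)OC(=O)[C@@H]1CC=C(C)C(=O)C1(OC(=O)C=C(C)C)C(=O)OC(C)(C)C | intermediate
10 | (1R,6S)-4-methyl-6-[(3-methylbut-2-enoyl)oxy]-5-oxocyclohex-3-ene-1-carboxylic acid | OC(=O)[C@@H]1CC=C(C)C(=O)[C@H]1OC(=O)C=C(C)C | intermediate
11 | 4-methylpent-3-en-1-ol | CC(C)=CCCO | starting material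
12 | 4-methylpent-3-enal | CC(C)=CCC=O | intermediate
13 | rac-2-bromo-6-methylhepta-1,5-dien-3-ol | C=C(Br)C(O)CC=C(C)C | intermediate
14 | 2-bromo-6-methylhepta-1,5-dien-3-one | C=C(Br)C(=O)CC=C(C)C | intermediate
15 | (3R)-2-bromo-6-methylhepta-1,5-dien-3-ol | C=C(Br)[C@@H](CC=C(C)C)O | intermediate
16 | (3R)-2-bromo-6-methylhepta-1,5-dien-3-yl 3-methylbut-2-enoate | C=C(Br)[C@@H](CC=C(C)C)OC(=O)C=C(C)C | intermediate
17 | 1,3-dioxoisoindolin-2-yl (1R,6S)-4-methyl-6-[(3-methylbut-2-enoyl)oxy]-5-oxocyclohex-3-ene-1-carboxylate | O=C(ON1C(=O)c2ccccc2C1=O)[C@@H]3CC=C(C)C(=O)[C@H]3OC(=O)C=C(C)C | intermediate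
18 | (1S,6S)-3-methyl-6-{(3R)-6-methyl-3-[(3-methylbut-2-enoyl)oxy]hepta-1,5-dien-2-yl}-2-oxocyclohex-3-en-1-yl 3-methylbut-2-enoate | C=C([C@@H](CC=C(C)C)OC(=O)C=C(C)C)[C@@H]1CC=C(C)C(=O)[C@H]1OC(=O)C=C(C)C | intermediate
19 | (1S,2S,6S)-2-hydroxy-3-methyl-6-{(3R)-6-methyl-3-[(3-methylbut-2-enoyl)oxy]hepta-1,5-dien-2-yl}cyclohex-3-en-1-yl 3-methylbut-2-enoate | C=C([C@@H](CC=C(C)C)OC(=O)C=C(C)C)[C@@H]1CC=C(C)[C@H](O)[C@H]1OC(=O)C=C(C)C | intermediate
20 | (1R,2R,3S,4S,6S)-2-hydroxy-1-methyl-4-{(3R)-6-methyl-3-[(3-methylbut-2-enoyl)oxy]hepta-1,5-dien-2-yl}-7-oxabicyclo[4.1.0]heptan-3-yl 3-methylbut-2-enoate | C=C([C@@H](CC=C(C)C)OC(=O)C=C(C)C)[C@@H]1C[C@@H]2O[C@]2(C)[C@H](O)[C@H]1OC(=O)C=C(C)C | intermediate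
21 | (1S,3S,4S,6S)-1-methyl-4-{(3R)-6-methyl-3-[(3-methylbut-2-enoyl)oxy]hepta-1,5-dien-2-yl}-2-oxo-7-oxabicyclo[4.1.0]heptan-3-yl 3-methylbut-2-enoate | C=C([C@@H](CC=C(C)C)OC(=O)C=C(C)C)[C@@H]1C[C@@H]2O[C@]2(C)C(=O)[C@H]1OC(=O)C=C(C)C | target

## Step count and least certain steps

Total: 15 steps. Longest linear sequence: 9 steps (11 through steps 6–10, then 12–15). The ring branch from 1 is 8 steps.

**Step 5 (key step).**
- What may go wrong:
  - slow or poorly face-selective conjugate addition, because the donor carbon is fully substituted and carries an acyloxy group;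
  - consumption of the amine catalyst by acyl transfer from the activated ester of 4;
  - under acid, loss of senecioic acid across C1–C6 followed by aromatisation;
  - incomplete cleavage of the unactivated C1 tert-butyl ester.
- Fallback (sets out from 1 and 7, returns at 10): the C6 oxygen is introduced after the ring is made. Ketoester 1, the parent donor of this annulation, and enal 7 would go through the same amine-catalysed addition to di-tert-butyl (2R)-2-(2-oxoethyl)-3-propanoylbutanedioate F1 and, with TsOH in the same flask, to (1R)-4-methyl-5-oxocyclohex-3-ene-1-carboxylic acid F2. α′-Acyloxylation of F2 with Mn(OAc)3·2H2O in the presence of an excess of acid 3 (benzene, reflux) would then place the senecioate on C6 trans to the carboxyl and give 10.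

**Step 12.**
- What may go wrong:
  - β-acyloxy elimination from the alkenylnickel intermediate derived from 16 (allene formation), or insertion of zerovalent nickel into the allylic C–O bond;
  - on the ring side, a 1,2-acyloxy shift of the C1 radical or elimination across C1–C6 with aromatisation;
  - reductive cleavage of the α-acyloxy ketone by zinc;
  - insufficient preference for the trans isomer at C1.
- Fallback (sets out from 15 and 17, returns at 18): the chain is coupled without a leaving group next to the metal and the ester is added afterwards. Alcohol 15 would be silylated (TBSCl, imidazole, DMF) to tert-butyl{[(3R)-2-bromo-6-methylhepta-1,5-dien-3-yl]oxy}dimethylsilane F3. The same reductive coupling with 17 would give (1S,6S)-6-{(3R)-3-[(tert-butyldimethylsilyl)oxy]-6-methylhepta-1,5-dien-2-yl}-3-methyl-2-oxocyclohex-3-en-1-yl 3-methylbut-2-enoate F4. HF·pyridine in THF would free (1S,6S)-6-[(3R)-3-hydroxy-6-methylhepta-1,5-dien-2-yl]-3-methyl-2-oxocyclohex-3-en-1-yl 3-methylbut-2-enoate F5, and Steglich esterification of F5 with acid 3 would give 18.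

**Step 9.**
- What may go wrong: isomerisation of the skipped enone 14 into conjugation or its polymerisation before reduction, and insufficient discrimination between the two carbonyl substituents by the catalyst.
- Fallback (sets out from 13, returns at 15): ketone 14 is bypassed by a classical resolution. Racemic 13 would be esterified with (S)-2-methoxy-2-phenylacetic acid (DCC, DMAP) to (3R)-2-bromo-6-methylhepta-1,5-dien-3-yl (2S)-2-methoxy-2-phenylacetate F6 and its diastereomer (3S)-2-bromo-6-methylhepta-1,5-dien-3-yl (2S)-2-methoxy-2-phenylacetate F7. These would be separated by chromatography, and methanolysis of F6 (K2CO3, MeOH) would give 15.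

**Step 13.**
- What may go wrong: hydride delivery from the wrong face if the C6 ester distorts the half-chair, and migration of the senecioyl group from the C6 oxygen to the new C5 alkoxide in methanol.
- Fallback (sets out from 18, returns at 19): the reduction is moved from substrate control in a protic medium to catalyst control in an aprotic one. (S)-2-Methyl-CBS-oxazaborolidine with catecholborane in toluene at −78 °C, with the 2-methylalkenyl side of the ketone as the large group, is expected to give the same C5 configuration without an alkoxide intermediate. No new compound is formed.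

## Further compounds

F1 | step 5 | di-tert-butyl (2R)-2-(2-oxoethyl)-3-propanoylbutanedioate (both C3 epimers) | CC(C)(C)OC(=O)[C@H](CC=O)C(C(=O)CC)C(=O)OC(C)(C)C
F2 | step 5 | (1R)-4-methyl-5-oxocyclohex-3-ene-1-carboxylic acid | OC(=O)[C@@H]1CC=C(C)C(=O)C1
F3 | step 12 | tert-butyl{[(3R)-2-bromo-6-methylhepta-1,5-dien-3-yl]oxy}dimethylsilane | C=C(Br)[C@@H](CC=C(C)C)O[Si](C)(C)C(C)(C)C
F4 | step 12 | (1S,6S)-6-{(3R)-3-[(tert-butyldimethylsilyl)oxy]-6-methylhepta-1,5-dien-2-yl}-3-methyl-2-oxocyclohex-3-en-1-yl 3-methylbut-2-enoate | C=C([C@@H](CC=C(C)C)O[Si](C)(C)C(C)(C)C)[C@@H]1CC=C(C)C(=O)[C@H]1OC(=O)C=C(C)C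
F5 | step 12 | (1S,6S)-6-[(3R)-3-hydroxy-6-methylhepta-1,5-dien-2-yl]-3-methyl-2-oxocyclohex-3-en-1-yl 3-methylbut-2-enoate | C=C([C@@H](CC=C(C)C)O)[C@@H]1CC=C(C)C(=O)[C@H]1OC(=O)C=C(C)C
F6 | step 9 | (3R)-2-bromo-6-methylhepta-1,5-dien-3-yl (2S)-2-methoxy-2-phenylacetate | C=C(Br)[C@@H](CC=C(C)C)OC(=O)[C@@H](OC)c1ccccc1
F7 | step 9 | (3S)-2-bromo-6-methylhepta-1,5-dien-3-yl (2S)-2-methoxy-2-phenylacetate | C=C(Br)[C@H](CC=C(C)C)OC(=O)[C@@H](OC)c1ccccc1
F0 | step 13 | none | none
A1 | alternative 1 | (1S,2R,6S)-6-{(3R)-3-[(tert-butyldimethylsilyl)oxy]-6-methylhepta-1,5-dien-2-yl}-3-methylcyclohex-3-ene-1,2-diol | C=C([C@@H](CC=C(C)C)O[Si](C)(C)C(C)(C)C)[C@@H]1CC=C(C)[C@@H](O)[C@H]1O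
A2 | alternative 1 | (2Z,5S,7R)-7-[(tert-butyldimethylsilyl)oxy]-5-formyl-2,10-dimethyl-6-methylideneundeca-2,9-dienal | O=C/C(C)=C\C[C@H](C=O)C(=C)[C@@H](CC=C(C)C)O[Si](C)(C)C(C)(C)C
A3 | alternative 2 | (1S,2S,6R)-2-[dimethyl(propan-2-yloxy)silyl]-6-{(2S)-2-[(4-methoxyphenyl)methoxy]-5-methylhex-4-enoyl}-3-methylcyclohex-3-en-1-yl 3-methylbut-2-enoate | O=C([C@@H](OCc2ccc(OC)cc2)CC=C(C)C)[C@@H]1CC=C(C)[C@H]([Si](C)(C)OC(C)C)[C@H]1OC(=O)C=C(C)C
A4 | alternative 2 | (E)-dimethyl(2-methylbuta-1,3-dien-1-yl)(propan-2-yloxy)silane | C=C/C(C)=C/[Si](C)(C)OC(C)C
A5 | alternative 2 | (1E,4S)-4-[(4-methoxyphenyl)methoxy]-7-methyl-3-oxoocta-1,6-dien-1-yl 3-methylbut-2-enoate | CC(C)=CC(=O)O/C=C/C(=O)[C@@H](OCc1ccc(OC)cc1)CC=C(C)C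
A6 | alternative 3 | (1S,6S)-3-methyl-6-{(3R)-6-methyl-3-[(3-methylbut-2-enoyl)oxy]hepta-1,5-dien-2-yl}-2-oxocyclohex-3-en-1-yl 3-methylbut-2-enoate | C=C([C@@H](CC=C(C)C)OC(=O)C=C(C)C)[C@@H]1CC=C(C)C(=O)[C@H]1OC(=O)C=C(C)C
A7 | alternative 3 | (4S,5S)-2-methyl-5-{(3R)-6-methyl-3-[(3-methylbut-2-enoyl)oxy]hepta-1,5-dien-2-yl}-3-oxoocta-1,7-dien-4-yl 3-methylbut-2-enoate | C=CC[C@H]([C@H](OC(=O)C=C(C)C)C(=O)C(C)=C)C(=C)[C@@H](CC=C(C)C)OC(=O)C=C(C)C
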